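**Plan**

Atoms carry the numbers of the target SMILES (C1 … O29); "exo" is the convex face of the C22-centred tricycle, "endo" the concave face.
Cuts, latest first: C4–C2 and C10–C4 (side chain); C27–C28, O24–C25 and C23–C28 (spirolactone); O15–C16 (γ-lactone); C18–C19; then C12–C22 by a retro-[3,3] shift that re-forms C10–C17; C10–C11; last the Diels–Alder bonds C10–C17 and C21–C23.
Enabling feature: the cis-fused cyclohexene C10–C11–C12–C22–C21–C23 and cyclopentane C16–C17–C18–C21–C22 (shared bond C21–C22) are the [3,3] image of a norbornene whose one-carbon bridge is C18 and whose two-carbon bridge is C23–C10.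
Forward: Diels–Alder gives the norbornene; the anionic oxy-Cope step opens it to the cyclohexene/cyclopentene pair; iodolactonisation closes the C13 lactone; Reformatsky addition/lactonisation closes the spirolactone; Heck coupling and conjugate addition join C4–C9 and C1–C3.
Stereochemistry: lipase resolution (C21); syn-methoxy-directed endo addition and the boat transition state (C12, C22); exo-face additions (C18, C23); anti iodolactonisation (C16); zinc chelation (C28); (R)-BINAP/rhodium (C4).

Key step: step 9

Remark: compound 3 is a racemate and is drawn as the enantiomer that is carried on; the lipase is assumed to follow the usual empirical rule for secondary alcohols, so the wanted enantiomer is taken as the hydrolysed alcohol.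

**Route**

Step 1
Reactants: 1 5,5-dimethoxy-1,2,3,4-tetrachlorocyclopenta-1,3-diene; 2 vinyl acetate
Product: 3 rac-endo-1,4,5,6-tetrachloro-7,7-dimethoxybicyclo[2.2.1]hept-5-en-2-yl acetate
Conditions: neat in excess 2, hydroquinone (trace), sealed tube, 170 °C
Reagents that add atoms: none
Why: Diels–Alder reaction of the cyclic, s-cis-locked chlorinated diene with the enol ester should give the endo acetate (acetate syn to the chlorinated alkene) as a racemate, forming C10–C17 and C21–C23.

Step 2
Reactants: 3 rac-endo-1,4,5,6-tetrachloro-7,7-dimethoxybicyclo[2.2.1]hept-5-en-2-yl acetate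
Product: 4 (1S,2R,4R)-1,4,5,6-tetrachloro-7,7-dimethoxybicyclo[2.2.1]hept-5-en-2-ol
Conditions: Candida rugosa lipase, phosphate buffer pH 7/acetone, 30 °C, stopped below half conversion
Reagents that add atoms: none
Why: Enzymatic kinetic resolution by lipase-catalysed ester hydrolysis, in which the empirical rule for secondary alcohols (bridgehead carbon large, C3 methylene medium) predicts the (2R) ester as the fast one, so the wanted alcohol is collected and the slow enantiomeric acetate is removed by chromatography.

Step 3
Reactants: 4 (1S,2R,4R)-1,4,5,6-tetrachloro-7,7-dimethoxybicyclo[2.2.1]hept-5-en-2-ol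
Product: 5 (1R,2R,4R)-7,7-dimethoxybicyclo[2.2.1]hept-5-en-2-ol
Conditions: Na, NH3 (l), EtOH, THF, −78 to −33 °C
Reagents that add atoms: none
Why: Dissolving-metal reduction should cleave the two vinylic and two bridgehead C–Cl bonds by electron transfer while the ketal, the alkene and the stereocentres stay untouched.

Step 4
Reactants: 5 (1R,2R,4R)-7,7-dimethoxybicyclo[2.2.1]hept-5-en-2-ol
Product: 6 (1R,4R)-7,7-dimethoxybicyclo[2.2.1]hept-5-en-2-one
Conditions: Dess–Martin periodinane, CH2Cl2, rt
Reagents that add atoms: none
Why: Dess–Martin oxidation of the secondary alcohol is near-neutral and should leave the ketal and the strained alkene alone, the chirality now resting on the two bridgeheads.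

Step 5
Reactants: 6 (1R,4R)-7,7-dimethoxybicyclo[2.2.1]hept-5-en-2-one
Product: 10 (1R,4S)-7,7-dimethoxy-3-methylidenebicyclo[2.2.1]hept-5-en-2-one, via lithium enolate 7 (not isolated), via Mannich base 8 (not isolated), via methiodide 9 (not isolated)
Conditions: LiHMDS, THF, −78 °C; Eschenmoser's salt, −78 °C to rt; MeI, rt; aq. NaHCO3/CH2Cl2
Reagents that add atoms: Eschenmoser's salt (dimethylmethylideneammonium iodide), C=[N+](C)C.[I-]
Why: Mannich reaction of the C3 enolate followed by quaternisation and Hofmann-type β-elimination should give the exocyclic enone, the aminomethyl group entering endo (anti to the syn-methoxy group) at a centre that the elimination removes.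

Step 6
Reactants: 11 propargyl alcohol
Product: 12 (E)-3-(tributylstannyl)prop-2-en-1-ol
Conditions: Bu3SnH, AIBN (cat.), neat, 80 °C
Reagents that add atoms: tributyltin hydride, CCCC[SnH](CCCC)CCCC
Why: Radical hydrostannation of the terminal alkyne under equilibrating conditions should favour the (E)-β-stannyl alkene, which is separated from its isomers by chromatography.

Step 7
Reactants: 12 (E)-3-(tributylstannyl)prop-2-en-1-ol
Product: 13 tert-butyldimethyl{[(E)-3-(tributylstannyl)prop-2-en-1-yl]oxy}silane
Conditions: TBSCl, imidazole, CH2Cl2, rt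
Reagents that add atoms: tert-butyldimethylsilyl chloride, CC(C)(C)[Si](C)(C)Cl
Why: Standard silylation of a primary alcohol gives an ether that survives organolithium, alkoxide and mild acid.

Step 8
Reactants: 13 tert-butyldimethyl{[(E)-3-(tributylstannyl)prop-2-en-1-yl]oxy}silane; 10 (1R,4S)-7,7-dimethoxy-3-methylidenebicyclo[2.2.1]hept-5-en-2-one
Product: 15 2-endo-[(E)-3-(tert-butyldimethylsilyloxy)prop-1-enyl]-7,7-dimethoxy-3-methylidenebicyclo[2.2.1]hept-5-en-2-exo-ol, via alkenyllithium 14 (not isolated)
Conditions: n-BuLi, THF, −78 °C; then 10, −78 °C; aq. NH4Cl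
Reagents that add atoms: none
Why: Tin–lithium exchange gives the configurationally stable (E)-alkenyllithium, which should add 1,2 to the non-enolisable enone from the endo face because the methoxy group lying over the exo face of C10 blocks the other side, placing the alkenyl group under C16=C22 and the hydroxyl exo.

Step 9
Reactants: 15 2-endo-[(E)-3-(tert-butyldimethylsilyloxy)prop-1-enyl]-7,7-dimethoxy-3-methylidenebicyclo[2.2.1]hept-5-en-2-exo-ol
Product: 18 cis-hydrindadiene enol triflate (C10–OTf; C10=C11; C12–CH2OTBS; C16=C17; C18 dimethyl ketal; C23=CH2; H12/H21/H22 all cis), via potassium alkoxide 16 (not isolated), via potassium dienolate 17 (not isolated)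
Conditions: KHMDS, 18-crown-6, THF, 0 °C to rt; then PhNTf2, −78 to 0 °C
Reagents that add atoms: N-phenylbis(trifluoromethanesulfonimide), O=S(=O)(N(c1ccccc1)S(=O)(=O)C(F)(F)F)C(F)(F)F
Why: Deprotonation gives the potassium alkoxide, whose oxyanion weakens C10–C17 so that the 1,5-diene C12=C11–C10–C17–C16=C22 undergoes a concerted [3,3]-sigmatropic shift (anionic oxy-Cope rearrangement) that forms C12–C22, breaks C10–C17 and releases the strain of the bicyclo[2.2.1] skeleton. The closest known reaction type is the rearrangement of 2-endo-vinylnorborn-5-en-2-olates to cis-bicyclo[4.3.0]nonenone enolates. The six-membered ring C10–C11–C12–C22–C21–C23 is closed by the pericyclic bond formation itself, the tether C10–C23–C21 being already in place, while the former bicycle is left as the cyclopentene C16–C17–C18–C21–C22. Both new stereocentres come from the boat transition state that the bicycle enforces: bonding to the endo face of C22 fixes the cis C21–C22 fusion, and the (E) geometry puts C13 at C12 on the same side as C16. The step needs the alkenyl group endo and a regiodefined enolate; the first is secured in step 8, the second by O-sulfonylation of the C10=C11 dienolate before any proton transfer, which also masks the C10 carbonyl and deactivates C10=C11 toward the later ozonolyses. The C23 methylene offers no second 1,5-diene, so only the intended shift is open.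

Step 10
Reactants: 18 cis-hydrindadiene enol triflate
Product: 19 cyclopentenone (C18 ketone conjugated with C16=C17; otherwise as 18)
Conditions: PPTS, acetone/H2O, rt
Reagents that add atoms: water, O
Why: Acid-catalysed hydrolysis of the allylic dimethyl ketal is fast through an allyl-stabilised oxocarbenium ion and mild enough for the silyl ether, the triflate and the β,γ-placed methylene.

Step 11
Reactants: 19 cyclopentenone
Product: 20 tertiary allylic alcohol (C18 methyl exo and hydroxyl endo)
Conditions: MeMgBr, CeCl3, THF, −78 °C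
Reagents that add atoms: methylmagnesium bromide, C[Mg]Br
Why: Organocerium 1,2-addition to the enone is too weakly basic to enolise C21 and should come from the convex face of the cis-fused bicycle, anti to C23 on C21, which sets C18 with the methyl exo and the hydroxyl endo.

Step 12
Reactants: 20 tertiary allylic alcohol
Product: 21 diol (free C13 hydroxymethyl)
Conditions: HF·pyridine, pyridine, THF, 0 °C to rt
Reagents that add atoms: none
Why: Buffered fluoride desilylation of the primary ether should neither cleave the enol triflate nor ionise the tertiary allylic alcohol.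

Step 13
Reactants: 21 diol
Product: 23 C13 carboxylic acid, via aldehyde 22 (not isolated)
Conditions: TEMPO (cat.), PhI(OAc)2, MeCN/H2O, rt
Reagents that add atoms: water, O
Why: Oxoammonium (TEMPO/PhI(OAc)2) oxidation in aqueous acetonitrile takes the primary alcohol through the aldehyde hydrate to the acid and leaves the tertiary alcohol and the alkenes alone.

Step 14
Reactants: 23 C13 carboxylic acid
Product: 24 iodolactone (γ-lactone C13–O15–C16; iodine exo on C17)
Conditions: I2, NaHCO3, MeCN/H2O, 0 °C, dark
Reagents that add atoms: iodine, II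
Why: Iodolactonisation, in which the endo carboxylate opens the iodonium ion of C16=C17 at C16 in a 5-exo closure with anti addition, sets C16 (O15 endo, cis to C12) while the electron-poor triflyloxy diene does not compete.

Step 15
Reactants: 24 iodolactone
Product: 25 tricyclic lactone triflate with C23 methylene
Conditions: Bu3SnH, AIBN (cat.), benzene, 80 °C
Reagents that add atoms: none
Why: Radical dehalogenation removes the iodine, the C17 radical having no alkene placed for a favourable cyclisation.

Step 16
Reactants: 25 tricyclic lactone triflate with C23 methylene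
Product: 27 C23 ketone (2-triflyloxy enone), via ozonide 26 (not isolated)
Conditions: O3, CH2Cl2, −78 °C; then PPh3, −78 °C to rt
Reagents that add atoms: ozone, [O-][O+]=O
Why: Ozonolysis should cleave the exocyclic methylene selectively because the only other alkene, the enol triflate C10=C11, is strongly deactivated toward the electrophilic oxidant.

Step 17
Reactants: 27 C23 ketone
Product: 28 C23 vinyl carbinol (vinyl exo and hydroxyl endo)
Conditions: CH2=CHMgBr, CeCl3, THF, −78 °C
Reagents that add atoms: vinylmagnesium bromide, C=C[Mg]Br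
Why: Organocerium 1,2-addition should deliver the vinyl group to the convex face of the bowl-shaped tricycle, cerium being held between the endo C18 alkoxide and the carbonyl oxygen, which sets C23 with C28 exo and O24 endo while the low basicity spares C12–H and the lactone.

Step 18
Reactants: 28 C23 vinyl carbinol
Product: 30 α-hydroxy aldehyde (C28 formyl on C23), via ozonide 29 (not isolated)
Conditions: O3, CH2Cl2, −78 °C; then PPh3
Reagents that add atoms: ozone, [O-][O+]=O
Why: Ozonolysis of the monosubstituted vinyl group beside the deactivated enol triflate should give the aldehyde, which is used without storage.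

Step 19
Reactants: 30 α-hydroxy aldehyde
Product: 32 bis-lactone triflate (spiro γ-lactone C23–O24–C25–C27–C28 with C28 hydroxyl syn to C10), via hydroxy ester 31 (not isolated)
Conditions: Zn (activated), BrCH2CO2Me, THF, 0 °C to rt; aq. HCl work-up; camphorsulfonic acid (cat.), CH2Cl2, rt
Reagents that add atoms: methyl bromoacetate, COC(=O)CBr
Why: Reformatsky reaction under chelation control, zinc bridging the C23 alkoxide and the aldehyde oxygen so that the zinc enolate attacks C28 from the side of the small exo hydrogen on C21 and not past the triflate on C10, should set C28 with O29 syn to C10, after which the tertiary C23 oxygen closes the γ-lactone on the ester.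

Step 20
Reactants: 32 bis-lactone triflate
Product: 33 methyl (E)-3-(C10-yl)acrylate dienoate
Conditions: methyl acrylate, Pd(OAc)2 (cat.), NaHCO3, n-Bu4NCl, DMF, 50 °C
Reagents that add atoms: methyl acrylate, C=CC(=O)OC
Why: Heck reaction of the enol triflate with the acrylate (oxidative addition, syn insertion, syn β-hydride elimination) should give the (E)-dienoate under bicarbonate conditions too mild to enolise the lactone.

Step 21
Reactants: 33 methyl (E)-3-(C10-yl)acrylate dienoate
Product: 34 CNP0148106.2 (target)
Conditions: isopropenylboronic acid pinacol ester, [Rh(OH)((R)-binap)]2 (cat.), dioxane/H2O, 40 °C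
Reagents that add atoms: isopropenylboronic acid pinacol ester, CC(=C)B1OC(C)(C)C(C)(C)O1
Why: Hayashi–Miyaura rhodium-catalysed asymmetric conjugate addition of the alkenylboronate to the enoate should favour 1,4-attack at C4 over 1,6-attack at the hindered C11, and the (R)-BINAP catalyst is expected to deliver the isopropenyl group to the α-re face of the (E)-enoate, giving (S) at C4 under catalyst control.

**Compound list**

1 | 5,5-dimethoxy-1,2,3,4-tetrachlorocyclopenta-1,3-diene | COC1(OC)C(Cl)=C(Cl)C(Cl)=C1Cl | starting material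
2 | vinyl acetate | C=COC(C)=O | starting material
3 | rac-endo-1,4,5,6-tetrachloro-7,7-dimethoxybicyclo[2.2.1]hept-5-en-2-yl acetate (racemate, drawn as the (1S,2R,4R) enantiomer) | CC(=O)O[C@@H]1C[C@]2(Cl)C(Cl)=C(Cl)[C@@]1(Cl)C2(OC)OC | intermediate
4 | (1S,2R,4R)-1,4,5,6-tetrachloro-7,7-dimethoxybicyclo[2.2.1]hept-5-en-2-ol (endo OH) | O[C@@H]1C[C@]2(Cl)C(Cl)=C(Cl)[C@@]1(Cl)C2(OC)OC | intermediate
5 | (1R,2R,4R)-7,7-dimethoxybicyclo[2.2.1]hept-5-en-2-ol (endo OH) | O[C@@H]1C[C@@H]2C=C[C@H]1C2(OC)OC | intermediate
6 | (1R,4R)-7,7-dimethoxybicyclo[2.2.1]hept-5-en-2-one | O=C1C[C@@H]2C=C[C@H]1C2(OC)OC | intermediate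
7 | lithium enolate of 6 | [Li+].[O-]C1=C[C@@H]2C=C[C@H]1C2(OC)OC | intermediate
8 | 3-endo-(dimethylaminomethyl)-7,7-dimethoxybicyclo[2.2.1]hept-5-en-2-one (Mannich base) | O=C1[C@H](CN(C)C)[C@@H]2C=C[C@H]1C2(OC)OC | intermediate
9 | trimethylammoniomethyl ketone iodide (methiodide of 8) | O=C1[C@H](C[N+](C)(C)C)[C@@H]2C=C[C@H]1C2(OC)OC.[I-] | intermediate
10 | (1R,4S)-7,7-dimethoxy-3-methylidenebicyclo[2.2.1]hept-5-en-2-one | O=C1C(=C)[C@@H]2C=C[C@H]1C2(OC)OC | intermediate
11 | propargyl alcohol | C#CCO | starting material
12 | (E)-3-(tributylstannyl)prop-2-en-1-ol | OC/C=C/[Sn](CCCC)(CCCC)CCCC | intermediate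
13 | tert-butyldimethyl{[(E)-3-(tributylstannyl)prop-2-en-1-yl]oxy}silane | CC(C)(C)[Si](C)(C)OC/C=C/[Sn](CCCC)(CCCC)CCCC | intermediate
14 | (E)-3-(tert-butyldimethylsilyloxy)prop-1-enyllithium | [Li]/C=C/CO[Si](C)(C)C(C)(C)C | intermediate
15 | 2-endo-[(E)-3-(tert-butyldimethylsilyloxy)prop-1-enyl]-7,7-dimethoxy-3-methylidenebicyclo[2.2.1]hept-5-en-2-exo-ol | CC(C)(C)[Si](C)(C)OC/C=C/[C@]1(O)C(=C)[C@@H]2C=C[C@H]1C2(OC)OC | intermediate
16 | potassium alkoxide of 15 | CC(C)(C)[Si](C)(C)OC/C=C/[C@]1([O-])C(=C)[C@@H]2C=C[C@H]1C2(OC)OC.[K+] | intermediate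
17 | potassium C10=C11 dienolate of the cis-hydrindenone | [K+].[O-]C1=C[C@H](CO[Si](C)(C)C(C)(C)C)[C@@H]2C=CC(OC)(OC)[C@@H]2C1=C | intermediate
18 | cis-hydrindadiene enol triflate (C10–OTf, C10=C11, C12–CH2OTBS, C16=C17, C18 dimethyl ketal, C23=CH2; H12, H21, H22 cis) | FC(F)(F)S(=O)(=O)OC1=C[C@H](CO[Si](C)(C)C(C)(C)C)[C@@H]2C=CC(OC)(OC)[C@@H]2C1=C | intermediate
19 | cyclopentenone (C18 ketone, C16=C17) | FC(F)(F)S(=O)(=O)OC1=C[C@H](CO[Si](C)(C)C(C)(C)C)[C@@H]2C=CC(=O)[C@@H]2C1=C | intermediate
20 | tertiary allylic alcohol (C18 methyl exo, hydroxyl endo) | FC(F)(F)S(=O)(=O)OC1=C[C@H](CO[Si](C)(C)C(C)(C)C)[C@@H]2C=C[C@](C)(O)[C@@H]2C1=C | intermediate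
21 | diol (C13 hydroxymethyl, C18 carbinol) | FC(F)(F)S(=O)(=O)OC1=C[C@H](CO)[C@@H]2C=C[C@](C)(O)[C@@H]2C1=C | intermediate
22 | C13 aldehyde | FC(F)(F)S(=O)(=O)OC1=C[C@H](C=O)[C@@H]2C=C[C@](C)(O)[C@@H]2C1=C | intermediate
23 | C13 carboxylic acid | FC(F)(F)S(=O)(=O)OC1=C[C@H](C(=O)O)[C@@H]2C=C[C@](C)(O)[C@@H]2C1=C | intermediate
24 | iodolactone (O15 endo on C16, iodine exo on C17) | FC(F)(F)S(=O)(=O)OC1=C[C@@H]2C(=O)O[C@@H]3[C@@H](I)[C@](C)(O)[C@@H]([C@H]23)C1=C | intermediate
25 | tricyclic lactone triflate with C23 methylene | FC(F)(F)S(=O)(=O)OC1=C[C@@H]2C(=O)O[C@@H]3C[C@](C)(O)[C@@H]([C@H]23)C1=C | intermediate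
26 | spiro-1,2,4-trioxolane (ozonide) at C23 of 25, both C23 epimers | FC(F)(F)S(=O)(=O)OC1=C[C@@H]2C(=O)O[C@@H]3C[C@](C)(O)[C@@H]([C@H]23)C14OCOO4 | intermediate
27 | C23 ketone (2-triflyloxy enone) | FC(F)(F)S(=O)(=O)OC1=C[C@@H]2C(=O)O[C@@H]3C[C@](C)(O)[C@@H]([C@H]23)C1=O | intermediate
28 | C23 vinyl carbinol (vinyl exo, hydroxyl endo) | FC(F)(F)S(=O)(=O)OC1=C[C@@H]2C(=O)O[C@@H]3C[C@](C)(O)[C@@H]([C@H]23)[C@@]1(O)C=C | intermediate
29 | 1,2,4-trioxolane (ozonide) of the vinyl group of 28, both C28 epimers | FC(F)(F)S(=O)(=O)OC1=C[C@@H]2C(=O)O[C@@H]3C[C@](C)(O)[C@@H]([C@H]23)[C@@]1(O)C4OCOO4 | intermediate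
30 | α-hydroxy aldehyde (C28 formyl exo on C23) | FC(F)(F)S(=O)(=O)OC1=C[C@@H]2C(=O)O[C@@H]3C[C@](C)(O)[C@@H]([C@H]23)[C@@]1(O)C=O | intermediate
31 | methyl (3S)-3-hydroxy-3-(C23-yl)propanoate (hydroxy ester) | FC(F)(F)S(=O)(=O)OC1=C[C@@H]2C(=O)O[C@@H]3C[C@](C)(O)[C@@H]([C@H]23)[C@@]1(O)[C@@H](O)CC(=O)OC | intermediate
32 | bis-lactone triflate (spirolactone with (S)-C28 hydroxyl) | FC(F)(F)S(=O)(=O)OC1=C[C@@H]2C(=O)O[C@@H]3C[C@](C)(O)[C@@H]([C@H]23)[C@]12OC(=O)C[C@@H]2O | intermediate
33 | methyl (E)-3-(C10-yl)acrylate dienoate | COC(=O)/C=C/C1=C[C@@H]2C(=O)O[C@@H]3C[C@](C)(O)[C@@H]([C@H]23)[C@]12OC(=O)C[C@@H]2O | intermediate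
34 | CNP0148106.2 | C=C(C)[C@H](CC(=O)OC)C1=C[C@@H]2C(=O)O[C@@H]3C[C@](C)(O)[C@@H]([C@H]23)[C@]12OC(=O)C[C@@H]2O | target

**Count and risks**

Total steps: 21. Longest linear sequence: 19 steps (steps 1–5 and 8–21, from 1 to 34); the stannane branch (steps 6 and 7) joins at step 8.

Most likely to fail:

Step 19. Chelation may be incomplete, so that attack through an open, non-chelated transition state gives poor or reversed facial selectivity at C28; acid may also dehydrate the β-hydroxy lactone. The fallback replaces substrate control by reagent control. It sets out from 30: (−)-B-allyldiisopinocampheylborane (the reagent made from (+)-α-pinene; Et2O, −78 °C, ethanolamine work-up) adds allyl to the si face of the aldehyde and should give the (S)-configured homoallylic alcohol F1. Ozonolysis of its terminal alkene (O3, CH2Cl2, −78 °C; PPh3), which the enol triflate tolerates, gives a β-hydroxy aldehyde that closes onto the C23 hydroxyl as the lactol F2. Fétizon oxidation (Ag2CO3 on Celite, benzene, 80 °C) oxidises the lactol in preference to the secondary alcohol and comes back to the route at 32.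

Step 21. Insertion at the hindered C4 may be slow and lose out to protodeboronation or 1,6-addition; the chiral substrate may override the catalyst's facial preference; and the basic rhodium hydroxide may move C10=C11 into conjugation with the lactone. The fallback builds C4 by a sigmatropic shift instead. It sets out from 32: Stille coupling with (E)-2-methyl-3-(tributylstannyl)prop-2-en-1-ol (Pd(PPh3)4, CuI, LiCl, DMF, rt) gives the dienol F3. Johnson–Claisen rearrangement (MeC(OMe)3, propionic acid (cat.), toluene, 110 °C) then forms C4–C5 through a chair transition state, the transposed alkene becoming the isopropenyl group and the ketene acetal the methyl ester. This arrives directly at 34; the C4 epimer, if formed, is removed by chromatography.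

Step 17. The vinyl reagent may act as a base at C12–H (γ to the enone and α to the lactone), the C18 alkoxide may trigger retro-aldol opening of the cyclopentane, or the nucleophile may attack the triflate sulfur. The fallback avoids the C23 ketone altogether and keeps the methylene carbon as C28. It sets out from 25: hydrogen-bond-directed dihydroxylation (OsO4·TMEDA, CH2Cl2, −78 °C; aq. NaHSO3), in which the endo C18 hydroxyl, 1,3-syn to the endo face of C23, guides both oxygens to the concave face, should give the triol F4 with O24 endo and the hydroxymethyl group exo. Parikh–Doering oxidation (SO3·pyridine, DMSO, i-Pr2NEt, 0 °C) of the only primary alcohol returns to the route at 30 and replaces steps 16–18.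

**Further compounds**

F1 | step 19 | (S)-homoallylic alcohol (C23 carbinol bearing CH(OH)CH2CH=CH2) | FC(F)(F)S(=O)(=O)OC1=C[C@@H]2C(=O)O[C@@H]3C[C@](C)(O)[C@@H]([C@H]23)[C@@]1(O)[C@@H](O)CC=C
F2 | step 19 | spiro lactol (C25 hemiacetal, both anomers) | FC(F)(F)S(=O)(=O)OC1=C[C@@H]2C(=O)O[C@@H]3C[C@](C)(O)[C@@H]([C@H]23)[C@]12OC(O)C[C@@H]2O
F3 | step 21 | (E)-dienol (C10 bearing CH=C(CH3)CH2OH) | OC/C(C)=C/C1=C[C@@H]2C(=O)O[C@@H]3C[C@](C)(O)[C@@H]([C@H]23)[C@]12OC(=O)C[C@@H]2O
F4 | step 17 | triol (C23 endo hydroxyl and exo hydroxymethyl) | FC(F)(F)S(=O)(=O)OC1=C[C@@H]2C(=O)O[C@@H]3C[C@](C)(O)[C@@H]([C@H]23)[C@@]1(O)CO
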